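At the reading, after 40 h, each flask holds the X that its L has made so far, while L has been turning into J, which appears in no step that makes X.

    L → J (k1 = 0.0065 h⁻¹, Ea1 = 240 kJ mol⁻¹)
    2 G → G2 (k2 = 0.35 M⁻¹ h⁻¹, Ea2 = 60.0 kJ mol⁻¹)
    G + L → X + L, rate k3*[G]*[L]/(1 + ([G]/Km3) + ([X]/Kp3)) (Km3 = 0.11 M, Kp3 = 0.061 M, k3 = 8200 M⁻¹ h⁻¹, Ea3 = 46.0 kJ mol⁻¹)
    (constants at 20 °C)

common to all: G 0.050 M; L 25 µM; time 40 h

| flask | temperature |
|---|---|
| Monday's | 50 °C |
| Thursday's | 5 °C |
| Wednesday's | 35 °C |
| Sunday's | 20 °C |

- a species is counted by the G in it: one G2 counts as two
- for a step with 2 of a species take k times the square, and two of it per event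
- the constants hold at 20 °C; other temperatures follow from the activation energies

1. the best flask by amount of X, in percent of the G charged; "all alike" if 1.5 percentage points covers them all (Monday's / Thursday's / Wednesday's / Sunday's / all alike)
2. amount of X at the end, in percent of the G charged, Monday's
3. amount of X at the end, in percent of the G charged, Thursday's
4. amount of X at the end, in percent of the G charged, Wednesday's
5. amount of X at the end, in percent of the G charged, Sunday's

**Catalyst budget.** L decays first-order with a constant kd, so the time-integral of cL has a closed form: the charge of L times (one − e^(−kd·t))/kd. Multiplying this integral by kc, the constant of the catalytic step, and dividing by D, the denominator of its rate law with the charged G and no X, gives the catalyst budget B. If no other step touched G and D held, the fraction of G turned to X would be one − e^(−B). Here D is 1.45. In Monday's flask kd is 60.7 h⁻¹, so the catalyst budget B comes to 0.0134. Step 2 takes hardly any of Monday's G during one lifetime of L, so the hand value for Monday's X is 1.33%.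

**The charges.** B is proportional to the charge of L, so in Monday's flask, where B is small, a small relative change in L passes whole into X by hand. A small change in G passes on to Monday's X, in percent of the G charged, with opposite sign and a weight of 31.0%, the share of the G term in D.

**The time.** Monday's kd·t is 2428, so the exponential term has vanished and a longer run adds nothing to B, whereas Sunday's kd·t is 0.260, so there a longer run still adds to B.

**The temperature.** From the coldest to the hottest flask kc rises by 16 and kd by 1.9 × 10⁶. B therefore reads 4.96 for Sunday's, 2.04 for Thursday's and 0.450 for Wednesday's. The hand reckoning thus puts Sunday's first, with X at 99.3%, 87.0% and 36.2% for these three, each reckoned with no other step on G and with D held.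

**The forecast.** The forecast names Sunday's, with 1.33% for Monday's, 77.8% for Thursday's, 31% for Wednesday's and 87.5% for Sunday's, starting from this: “first-order loss gives an effective enzyme time”. Its Sunday's figure stands below the hand value, and so do its Thursday's and Wednesday's.

**The result.** Sunday's is highest at 87.5%, with 11.4% as G2 at the end, followed by Thursday's at 77.9%, Wednesday's at 32.5% and Monday's at 1.32%, against 1.33% from Monday's budget. Moved alone up or down by one common factor, Monday's settings shift X at most in the order L (0.39 points), then G (0.11 points), then time (under 0.05 points).

**Warmer neighbour.** A flask like Sunday's kept at 45 °C has the charges and D of Monday's, and its kd·t of 596 again removes the exponential term. Its budget therefore follows from Monday's through 194 kJ mol⁻¹, the activation energy of L's decay minus that of catalysis, and comes to 0.0417, which means X at 4.08%. That flask ends with L at 0%, G2 at 86.7% and X at 4.02%.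

The constants are made up; no experiment stands behind them.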